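## Retrosynthetic overview

- **Feature:** the two ring C pyranones are joined by the chain C2–C3–C3''–C2''. The ring A aroyl carbons C4 and C4'' sit on its inner atoms and the anisyl rings B on its outer atoms. This is a head-to-head chalcone dimer that lacks only a C2–C2'' bond.
- **Late stage:** the target is (2S,3R,2''S,3''S), that is 2,3-trans and 2'',3''-cis. After debenzylation is disconnected, C3'' alone is inverted. This leads back, through an enol ether and its kinetic protonation, to the C2-symmetric trans,trans biflavanone (2S,3R,2''S,3''R).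
- **Ring C disconnection:** both O1–C2 bonds are disconnected while C2–C2'' is restored. The precursor is an all-trans 1,2-diaroyl-3,4-dianisylcyclobutane, opened oxidatively with its two 2'-phenols as internal nucleophiles.
- **Cyclobutane:** it comes from enantioselective head-to-head [2+2] photodimerisation of a 2'-hydroxychalcone. This forms C3–C3'' and the sacrificial C2–C2''. The chalcone is made from phloroacetophenone, BnBr and anisaldehyde.
- **Ring order:** cyclobutane in step 3, then rings C and C'' as the cyclobutane is cleaved in step 4.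

Key step: step 3

Assumption: the (S,S)-tBu-PyBox/Sc(OTf)3 complex is taken to give the (1S,2S,3R,4R) dimer; if the mirror image forms, the equally available (R,R) ligand is used and nothing else changes.

Numbering: flavanone numbering is used throughout, and the doubly primed unit is the one that ends 2'',3''-cis.

## Route

Step 1
Reactants: 1 2',4',6'-trihydroxyacetophenone; 2 benzyl bromide
Product: 3 2'-hydroxy-4',6'-bis(benzyloxy)acetophenone
Conditions: BnBr (2.1 equiv), K2CO3 (2.2 equiv), DMF, rt to 50 °C
Reagents that add atoms: benzyl bromide (2), BrCc1ccccc1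
Why: Williamson ether synthesis in which the para-OH and one ortho-OH are alkylated, while the last ortho-OH is hydrogen-bonded to the acetyl oxygen and too poorly nucleophilic to compete for the limited halide; no stereocentre is formed.

Step 2
Reactants: 3 2'-hydroxy-4',6'-bis(benzyloxy)acetophenone; 4 4-methoxybenzaldehyde
Product: 5 (E)-2'-hydroxy-4',6'-bis(benzyloxy)-4-methoxychalcone
Conditions: KOH (50% aq, excess), EtOH, rt; then cold 1 M HCl to pH 5
Reagents that add atoms: 4-methoxybenzaldehyde (4), COc1ccc(C=O)cc1
Why: Claisen–Schmidt condensation of the methyl ketone with a non-enolisable aldehyde, where E1cB dehydration gives the conjugated E alkene and the phenoxide formed in strong base keeps the chalcone from closing to the flavanone.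

Step 3
Reactants: 5 (E)-2'-hydroxy-4',6'-bis(benzyloxy)-4-methoxychalcone (two molecules)
Product: 7 (1S,2S,3R,4R)-1,2-bis[2-hydroxy-4,6-bis(benzyloxy)benzoyl]-3,4-bis(4-methoxyphenyl)cyclobutane (all-trans), via triplet 1,4-diradical 6 (not isolated)
Conditions: Sc(OTf)3 (10 mol%), (S,S)-tBu-PyBox (15 mol%), Ru(bpy)3(PF6)2 (2.5 mol%), iPrOAc/MeCN 3:1 (0.3 M, degassed), blue LED (455 nm), 0 °C to rt
Reagents that add atoms: none
Why: Proposed new method: 5 chelates the PyBox-bound Sc(OTf)3 through its carbonyl and 2'-OH oxygens, which lowers its triplet energy enough for energy transfer from photoexcited Ru(bpy)3(PF6)2, and the bound triplet joins its Cα to Cα of a free ground-state 5 (C3–C3'') to give the doubly 4-methoxybenzylic 1,4-diradical 6, which after intersystem crossing forms C2–C2''. The closest known reaction types are the chiral Lewis acid-catalysed, triplet-sensitised [2+2] photocycloaddition of 2'-hydroxychalcones with dienes or styrenes and the racemic sensitised head-to-head dimerisation of chalcones; a second chalcone as the alkene partner under asymmetric catalysis is the untested element. The only ring formed, the cyclobutane, is closed by radical recombination of the 1,4-diradical, that is a stepwise formal [2+2]. The aroyl carbon of the bound unit is set by the tert-butyl groups of the ligand, which leave one enone face open, the second aroyl carbon by the anti approach of the two bulky aroyl groups in the first bond formation, and the two anisyl carbons by closure of 6 with each anisyl trans to both ring neighbours. The step needs head-to-head regiochemistry, secured by the two anisyl groups that stabilise both radical centres of 6, together with trans aroyl groups and one absolute sense. Racemic background should be small because unbound 5 lies too high in triplet energy for this sensitiser and its directly excited singlet decays by proton transfer along the O–H···O=C bridge.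

Step 4
Reactants: 7 all-trans cyclobutane
Product: 9 (2S,3R,2''S,3''R)-5,7,5'',7''-tetrakis(benzyloxy)-4',4'''-dimethoxy-3,3''-biflavanone (2,3-trans and 2'',3''-trans; C2-symmetric), via monocyclised benzylic radical 8 (not isolated)
Conditions: undivided cell, graphite anode, Pt cathode, constant current to 2.1–2.3 F/mol, nBu4NPF6 (0.1 M), (2,4-Br2C6H3)3N (10 mol%), CH2Cl2/HFIP 4:1, 0 °C
Reagents that add atoms: none
Why: Proposed new method: the aminium mediator (or the anode) removes one electron from an anisyl ring of 7, and in the radical cation the strained, doubly 4-methoxybenzylic C2–C2'' bond is the weakest, so it breaks while the 2'-OH of the neighbouring aroyl group, which lies gauche to C2 and can reach the lobe opposite the departing carbon, closes ring C with inversion at C2 (H2 and H3 anti, 2,3-trans) to give radical 8. Radical 8 is oxidised much more easily than 7 to the benzylic cation, which the second phenol captures through a chair-like six-membered transition state with the anisyl group and C3 equatorial (2'',3''-trans), C3 and C3'' staying untouched and the two protons being reduced at the cathode. The closest known reaction types are the anodic or photoredox ring-opening 1,3-difunctionalisation of arylcyclopropanes, the anodic C–C cleavage of aryl-substituted donor–acceptor cyclobutanes and the mesolytic cleavage of bibenzyl radical cations with capture by oxygen nucleophiles; HFIP stabilises the radical cation and loosens the phenol–carbonyl hydrogen bond.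

Step 5
Reactants: 9 trans,trans tetrabenzyl biflavanone
Product: 10 mono tert-butyldimethylsilyl enol ether of 9 (ring C'' is a 4''-silyloxy-2''H-chromene with C3''=C4''; C2, C3 and C2'' unchanged in space)
Conditions: TBSOTf (1.05 equiv), Et3N (3 equiv), CH2Cl2, −20 to 0 °C
Reagents that add atoms: tert-butyldimethylsilyl triflate, CC(C)(C)[Si](C)(C)OS(=O)(=O)C(F)(F)F
Why: Soft enolisation to a silyl enol ether, in which the silyl triflate activates the electron-rich C4 carbonyl and Et3N removes the axial, stereoelectronically aligned C3–H of the diequatorial ring; the two ketones of C2-symmetric 9 are homotopic, so either gives the same product, one equivalent of triflate limits a second silylation, and the neutral enol ether cannot expel O1''.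

Step 6
Reactants: 10 mono silyl enol ether
Product: 12 (2S,3R,2''S,3''S)-5,7,5'',7''-tetrakis(benzyloxy)-4',4'''-dimethoxy-3,3''-biflavanone (2,3-trans and 2'',3''-cis), via tetrabutylammonium enolate 11 (not isolated)
Conditions: nBu4NF (1.2 equiv) premixed with AcOH (5 equiv), THF, −78 to −40 °C; pH 7 buffer
Reagents that add atoms: none
Why: Fluoride desilylation followed by kinetic (contra-thermodynamic) protonation of the enolate, where allylic strain with the C3'' substituent pushes the C2'' anisyl group pseudo-axial so that AcOH delivers the proton to C3'' from the opposite face, which leaves the C3 unit cis to the anisyl group (3''S); the acid already present quenches 11 before it can eliminate O1'' or equilibrate.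

Step 7
Reactants: 12 trans,cis tetrabenzyl biflavanone
Product: 13 (2S,3R,2''S,3''S)-5,7,5'',7''-tetrahydroxy-4',4'''-dimethoxy-3,3''-biflavanone (target)
Conditions: H2 (1 atm), 10% Pd/C, EtOAc/MeOH 1:1, rt
Reagents that add atoms: none
Why: Catalytic hydrogenolysis of the four benzyl aryl ethers under neutral conditions, as is routine for flavanones, which spares the C2–O1 bonds, the ketones and the methyl ethers and gives no enolisation that could return C3'' to the trans series.

## Compound list

1 | 2',4',6'-trihydroxyacetophenone | CC(=O)c1c(O)cc(O)cc1O | starting material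
2 | benzyl bromide | BrCc1ccccc1 | starting material
3 | 2'-hydroxy-4',6'-bis(benzyloxy)acetophenone | CC(=O)c1c(O)cc(OCc2ccccc2)cc1OCc1ccccc1 | intermediate
4 | 4-methoxybenzaldehyde | COc1ccc(C=O)cc1 | starting material
5 | (E)-2'-hydroxy-4',6'-bis(benzyloxy)-4-methoxychalcone | COc1ccc(/C=C/C(=O)c2c(O)cc(OCc3ccccc3)cc2OCc2ccccc2)cc1 | intermediate
6 | 2,3-diaroyl-1,4-bis(4-methoxyphenyl)butane-1,4-diyl, triplet 1,4-diradical (not isolated) | COc1ccc([CH][C@H](C(=O)c3c(O)cc(OCc4ccccc4)cc3OCc3ccccc3)[C@@H](C(=O)c3c(O)cc(OCc4ccccc4)cc3OCc3ccccc3)[CH]c2ccc(OC)cc2)cc1 | intermediate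
7 | (1S,2S,3R,4R)-1,2-bis[2-hydroxy-4,6-bis(benzyloxy)benzoyl]-3,4-bis(4-methoxyphenyl)cyclobutane, all-trans | COc1ccc([C@H]2[C@H](C(=O)c3c(O)cc(OCc4ccccc4)cc3OCc3ccccc3)[C@@H](C(=O)c3c(O)cc(OCc4ccccc4)cc3OCc3ccccc3)[C@@H]2c2ccc(OC)cc2)cc1 | intermediate
8 | (2S,3R)-flavanone bearing at C3 the open aroyl(4-methoxybenzyl radical) chain (not isolated) | COc1ccc([C@H]2Oc3cc(OCc4ccccc4)cc(OCc4ccccc4)c3C(=O)[C@@H]2[C@H]([CH]c2ccc(OC)cc2)C(=O)c2c(O)cc(OCc3ccccc3)cc2OCc2ccccc2)cc1 | intermediate
9 | (2S,3R,2''S,3''R)-tetrabenzyl biflavanone, trans,trans | COc1ccc([C@H]2Oc3cc(OCc4ccccc4)cc(OCc4ccccc4)c3C(=O)[C@@H]2[C@H]2C(=O)c3c(OCc4ccccc4)cc(OCc4ccccc4)cc3O[C@@H]2c2ccc(OC)cc2)cc1 | intermediate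
10 | mono TBS enol ether of 9 (C3''=C4'') | COc1ccc([C@H]2Oc3cc(OCc4ccccc4)cc(OCc4ccccc4)c3C(=O)[C@@H]2C2=C(O[Si](C)(C)C(C)(C)C)c3c(OCc4ccccc4)cc(OCc4ccccc4)cc3O[C@@H]2c2ccc(OC)cc2)cc1 | intermediate
11 | tetrabutylammonium C3''=C4'' enolate (not isolated) | COc1ccc([C@H]2Oc3cc(OCc4ccccc4)cc(OCc4ccccc4)c3C(=O)[C@@H]2C2=C([O-])c3c(OCc4ccccc4)cc(OCc4ccccc4)cc3O[C@@H]2c2ccc(OC)cc2)cc1.CCCC[N+](CCCC)(CCCC)CCCC | intermediate
12 | (2S,3R,2''S,3''S)-tetrabenzyl biflavanone, trans,cis | COc1ccc([C@H]2Oc3cc(OCc4ccccc4)cc(OCc4ccccc4)c3C(=O)[C@@H]2[C@@H]2C(=O)c3c(OCc4ccccc4)cc(OCc4ccccc4)cc3O[C@@H]2c2ccc(OC)cc2)cc1 | intermediate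
13 | (2S,3R,2''S,3''S)-5,7,5'',7''-tetrahydroxy-4',4'''-dimethoxy-3,3''-biflavanone | COc1ccc([C@H]2Oc3cc(O)cc(O)c3C(=O)[C@@H]2[C@@H]2C(=O)c3c(O)cc(O)cc3O[C@@H]2c2ccc(OC)cc2)cc1 | target

## Step count and risks

Total steps: 7. Longest linear sequence: 7 (1 to 13).

**Step 3**

- What may go wrong:
  - Face discrimination may be weak because the second chalcone is an unbound, flat partner.
  - The triplet may decay unproductively by E/Z isomerisation.
  - The Lewis acid may close 5 to the flavanone.
  - The chelating product may bind scandium and slow turnover.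
- Fallback, from 5 back to 7, with the absolute configuration taken from a covalent auxiliary instead of a catalyst:
  - 5 is acylated with (1S)-camphanic chloride (Et3N, DMAP, CH2Cl2) to the 2'-O-camphanoyl chalcone F1, which no longer has the proton-transfer decay channel.
  - F1 is dimerised by ordinary triplet sensitisation ([Ir(dF(CF3)ppy)2(dtbbpy)]PF6, blue LED, MeCN). This is the known head-to-head, all-trans chalcone dimerisation.
  - It should give two diastereomers, the (1S,2S,3R,4R) bis-camphanate F2 and the (1R,2R,3S,4S)-core bis-camphanate F3. They are separated by crystallisation or chromatography.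
  - Methanolysis of F2 (K2CO3, MeOH/THF, rt) returns 7.

**Step 4**

- What may go wrong:
  - Complete cycloreversion of the radical cation to two chalcone units may outrun phenol capture.
  - The remote carbonyl oxygen may capture the benzylic cation.
  - The product may be oxidised further at C2–H.
- Fallback, from 5 back to 9, which gives up the cyclobutane and builds C3–C3'' by known oxidative enol ether coupling:
  - 5 is closed with NaOAc in refluxing EtOH to the racemic flavanone F4.
  - F4 is resolved kinetically by asymmetric transfer hydrogenation (RuCl(p-cymene)(TsDPEN), HCO2H/Et3N), using the ligand antipode that reduces the 2R ketone faster. This leaves the (2S)-flavanone F5 and converts the other half into the (2R,4R)-cis-flavan-4-ol F6, which is removed by chromatography.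
  - TMSOTf/Et3N turns F5 into the trimethylsilyl enol ether F7.
  - Ag2O in DMSO couples two molecules of F7 at C3, each anti to its own C2 anisyl group. This should give the trans,trans isomer 9.

**Step 6**

- What may go wrong:
  - The proton may be delivered to both faces, because the C3 unit also shields the enolate.
  - The aryloxide O1'' may be expelled from the enolate, which would scramble C2''.
  - The new ring may equilibrate back to trans.
- Fallback, from 9 back to 12, replacing kinetic control with thermodynamic control and bypassing steps 5 and 6: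
  - 9 is equilibrated with catalytic DBU in toluene at rt to 40 °C.
  - The C3 epimers are separated by chromatography. Unchanged 9 and the (2S,3S,2''S,3''S) cis,cis isomer F8 are returned to the equilibration.
  - The unsymmetrical 12 gains a statistical factor over its two C2-symmetric partners.

## Further compounds

F1 | step 3 | (E)-2'-O-[(1S)-camphanoyl]-4',6'-bis(benzyloxy)-4-methoxychalcone | COc1ccc(/C=C/C(=O)c2c(OC(=O)[C@@]34CC[C@@](C)(C(=O)O3)C4(C)C)cc(OCc3ccccc3)cc2OCc2ccccc2)cc1
F2 | step 3 | bis-(1S)-camphanate of 7, (1S,2S,3R,4R) core | COc1ccc([C@H]2[C@H](C(=O)c3c(OC(=O)[C@@]45CC[C@@](C)(C(=O)O4)C5(C)C)cc(OCc4ccccc4)cc3OCc3ccccc3)[C@@H](C(=O)c3c(OC(=O)[C@@]45CC[C@@](C)(C(=O)O4)C5(C)C)cc(OCc4ccccc4)cc3OCc3ccccc3)[C@@H]2c2ccc(OC)cc2)cc1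
F3 | step 3 | diastereomeric bis-(1S)-camphanate, (1R,2R,3S,4S) core | COc1ccc([C@@H]2[C@@H](C(=O)c3c(OC(=O)[C@@]45CC[C@@](C)(C(=O)O4)C5(C)C)cc(OCc4ccccc4)cc3OCc3ccccc3)[C@H](C(=O)c3c(OC(=O)[C@@]45CC[C@@](C)(C(=O)O4)C5(C)C)cc(OCc4ccccc4)cc3OCc3ccccc3)[C@H]2c2ccc(OC)cc2)cc1
F4 | step 4 | racemic 5,7-bis(benzyloxy)-4'-methoxyflavanone | COc1ccc(C2Oc3cc(OCc4ccccc4)cc(OCc4ccccc4)c3C(=O)C2)cc1
F5 | step 4 | (2S)-5,7-bis(benzyloxy)-4'-methoxyflavanone | COc1ccc([C@H]2Oc3cc(OCc4ccccc4)cc(OCc4ccccc4)c3C(=O)C2)cc1
F6 | step 4 | (2R,4R)-5,7-bis(benzyloxy)-4'-methoxyflavan-4-ol, 2,4-cis | COc1ccc([C@@H]2Oc3cc(OCc4ccccc4)cc(OCc4ccccc4)c3[C@H](O)C2)cc1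
F7 | step 4 | (2S)-5,7-bis(benzyloxy)-2-(4-methoxyphenyl)-4-trimethylsilyloxy-2H-chromene | COc1ccc([C@H]2Oc3cc(OCc4ccccc4)cc(OCc4ccccc4)c3C(O[Si](C)(C)C)=C2)cc1
F8 | step 6 | (2S,3S,2''S,3''S)-tetrabenzyl biflavanone, cis,cis | COc1ccc([C@H]2Oc3cc(OCc4ccccc4)cc(OCc4ccccc4)c3C(=O)[C@H]2[C@@H]2C(=O)c3c(OCc4ccccc4)cc(OCc4ccccc4)cc3O[C@@H]2c2ccc(OC)cc2)cc1
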